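The runs come from a simulation for an exercise, noise included.

At 74 min the alder run read target equal to 26.1 % of its charge, more than the 20.4 % of the maple run.

| flask | starting material | target | time |
|---|---|---|---|
| alder | 200 mM |  |  |
| ash | 120 mM |  |  |
| maple | 100 mM |  |  |
| larch | 200 mM | 100 mM |  |
| birch | 44.0 mM |  | 74 min |

- alder run (time / min: [target] / mM): 5.6: 8.5; 17: 23.3; 33: 36.4; 52: 48.5; 74: 52.3
- ash run (time / min: [target] / mM): 5.6: 3.3; 17: 12.0; 33: 18.2; 52: 25.6; 74: 28.0
- maple run (time / min: [target] / mM): 5.6: 2.5; 17: 8.8; 33: 15.3; 52: 20.0; 74: 20.4
- larch run (time / min: [target] / mM): 5.6: 101.5; 17: 103.4; 33: 104.3; 52: 101.4; 74: 93.9

(readings scatter by 0.6 mM)

1. reaction order in [starting material] at the outset, round the charge of the alder run, defined at two percent of the starting material turned into target (one fixed amount of target, the same in the runs compared)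
2. target in the birch run at 74 min, as a share of the starting material charged
3. which of these the readings show (the product speeds the reaction / the product binds the substrate / the substrate is lost by itself / the product decays / nothing beyond the main steps)

- Overall: starting material -> target.
- Constant volume, constant temperature.
- What is held in complexes is read along with the free species.
- An order is taken over about fifteen percent of the charge, up and down.

My bench rule was simple: a first-order flask turns the same share in the same time, whatever its charge. So I took equal shares as the zero of my scale. Applied honestly, the rule gave the birch run the maple share. It stopped at one ratio. The alder share stood 28.2 % above the maple share, and the scatter was 2.94 % of the maple reading. So I measured the departure.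

share ratio = 1.28, charge ratio = 2.00

ln(share ratio) / ln(charge ratio) = 0.358

This is the share slope: the logarithm of the share ratio over the logarithm of the charge ratio, zero for equal shares. I carried it from the maple run down to the birch charge.

share in the birch run = maple share × (birch charge / maple charge)^slope = 15.2 %

Early on, the same slope plus one reads as an apparent order. The alder and maple readings at 17 min gave 1.40. This was a rough figure, taken at one time and not at one amount of target, and between the maple and alder charges. In the larch run, c(target) fell from 104.3 mM to 93.9 mM. Complexes are read along, so I chose decay.

The forecast differed in its numbers, with 1.6 and 14 %, and agreed that the product decays: “Mere binding or inhibition couldn't lower the reading, since complexes are counted, so the target decays.”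

The flask gave an order of 1.4, 15.6 % in the birch run, and the product decays.

    2 starting material ⇌ substrate dimer, settled at all times (5.450 /M)
    substrate dimer → target + starting material (0.03138 /min)
    target → decomposed product (0.01194 /min)

The share slope of 0.358 had put the birch run at 15.2 %, which is 0.40 percentage points below the flask. The larch run proves the loss, since its c(target) fell to 93.9 mM at 74 min, under the 100 mM it was charged with. In the birch run, the target stands at 15.6 % with the loss to decomposed product and at 24.3 % without it, so that loss takes 8.7 points.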